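**Retrosynthetic overview**

1. Numbering: C1 CHO, C2 its α-carbon, C3–C5 hydroxypropyl (OH on C3), ring C6(H)–C7(sp2)–C8–C9–C10(Me, OH)–C11(Me), chain C12–C24 with carbinol C17. The strategy rests on the ring bond C10–C11, which joins the tertiary carbinol to the quaternary carbon. It is cut to a C10 methyl ketone and a C11=C12 β-methyl enoate (C13 = ester carbon) and closed by a samarium ketyl 6-exo-trig cyclisation.
2. The acyclic keto enoate comes from an Evans syn aldol (C6–C7 bond; C6 permanent, C7 a temporary carbinol) of a 5-(PMB-oxy)pentanoyl imide with pent-4-enal, then Weinreb amide, methyl ketone and Horner–Wadsworth–Emmons olefination. The C10 ketone is unveiled last by Wacker oxidation, so no ketal has to be hydrolysed beside the C7 silyl ether.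
3. C13–C14 is cut to an alkylzinc (from the C13 ester) and an (E)-vinyl iodide made from geranial by asymmetric propargylation (C17) and carboalumination–iodination.
4. The tetrasubstituted C2=C7 enal is cut through a temporary eight-membered lactone: a 2-bromopropanoate on the C3 oxygen closes onto the C7 ketone (Reformatsky), elimination forces C1 cis to C6, and reduction then allylic oxidation release the enal and the C3 alcohol.
5. Ring order: cyclohexane (step 9, the only carbocycle); temporary lactone (closed in step 21, opened in step 23).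

Key step: step 9

Assumption: geranial is used as the pure 2E isomer, and the (R)-phosphoric acid in step 13 is taken to direct Re-face attack on geranial, as it does for aryl and alkenyl aldehydes, which gives 17R.

**Route**

Step 1
Reactants: 1 δ-valerolactone
Product: 2 5-[(4-methoxybenzyl)oxy]pentanoic acid
Conditions: KOH, PMBCl, toluene, reflux; then aq. HCl
Reagents that add atoms: 4-methoxybenzyl chloride, COc1ccc(CCl)cc1; potassium hydroxide, [K+].[OH-]
Why: Hydroxide should open the lactone and the alkoxide end of the hydroxy carboxylate is benzylated in a Williamson etherification, any PMB ester being saponified in the same pot.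

Step 2
Reactants: 2 5-[(4-methoxybenzyl)oxy]pentanoic acid; 3 (R)-4-benzyl-2-oxazolidinone
Product: 5 (R)-4-benzyl-3-{5-[(4-methoxybenzyl)oxy]pentanoyl}oxazolidin-2-one, via pivalic mixed anhydride 4 (not isolated)
Conditions: PivCl, Et3N, THF, −20 °C; then 3, LiCl, −20 °C → rt
Reagents that add atoms: none
Why: N-Acylation of the oxazolidinone through the mixed pivalic anhydride is the standard entry to Evans imides and needs no strong base.

Step 3
Reactants: 5 (R)-4-benzyl-3-{5-[(4-methoxybenzyl)oxy]pentanoyl}oxazolidin-2-one; 6 pent-4-enal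
Product: 8 (R)-4-benzyl-3-[(2R,3S)-3-hydroxy-2-{3-[(4-methoxybenzyl)oxy]propyl}hept-6-enoyl]oxazolidin-2-one, via Z-dibutylboron enolate 7 (not isolated)
Conditions: Bu2BOTf, i-Pr2NEt, CH2Cl2, −78 → 0 °C; 6, −78 → 0 °C; then H2O2, MeOH, pH 7 buffer
Reagents that add atoms: none
Why: Evans syn aldol: the Z-boron enolate reacts through a Zimmerman–Traxler chair with the imide dipoles opposed, and the benzyl group of the (R)-auxiliary shields one enolate face, which should set C6 (acyl C2, R) and C7 (acyl C3, S) in the syn relation.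

Step 4
Reactants: 8 syn aldol adduct
Product: 9 (2R,3S)-3-hydroxy-N-methoxy-2-{3-[(4-methoxybenzyl)oxy]propyl}-N-methylhept-6-enamide
Conditions: MeNHOMe·HCl, AlMe3, CH2Cl2, −20 → 0 °C
Reagents that add atoms: N,O-dimethylhydroxylamine hydrochloride, CNOC.Cl
Why: Aluminium amide transamidation to the Weinreb amide is reliable on β-hydroxy imides because the free C7 hydroxyl directs the reagent to the exocyclic carbonyl; the auxiliary is recovered.

Step 5
Reactants: 9 β-hydroxy Weinreb amide
Product: 10 (2R,3S)-N-methoxy-2-{3-[(4-methoxybenzyl)oxy]propyl}-N-methyl-3-(triethylsilyloxy)hept-6-enamide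
Conditions: TESOTf, 2,6-lutidine, CH2Cl2, −78 °C
Reagents that add atoms: triethylsilyl triflate, CC[Si](CC)(CC)OS(=O)(=O)C(F)(F)F
Why: Silylation of the secondary alcohol with a silyl triflate and a hindered base; TES is chosen because it can later be removed beside a tertiary TES ether and a TBS ether.

Step 6
Reactants: 10 silylated Weinreb amide
Product: 11 (3R,4S)-3-{3-[(4-methoxybenzyl)oxy]propyl}-4-(triethylsilyloxy)oct-7-en-2-one
Conditions: MeMgBr, THF, 0 °C
Reagents that add atoms: methylmagnesium bromide, C[Mg]Br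
Why: Weinreb ketone synthesis: the chelated tetrahedral intermediate prevents over-addition, and C6 should not be enolised at 0 °C.

Step 7
Reactants: 11 methyl ketone
Product: 12 ethyl (2E,4S,5S)-4-{3-[(4-methoxybenzyl)oxy]propyl}-3-methyl-5-(triethylsilyloxy)nona-2,8-dienoate
Conditions: (EtO)2P(O)CH2CO2Et, NaH, THF, 0 → 50 °C
Reagents that add atoms: triethyl phosphonoacetate, CCOC(=O)CP(=O)(OCC)OCC
Why: Horner–Wadsworth–Emmons olefination of the methyl ketone: reversible addition should let the branched C6 substituent end trans to the ester (2E, geometry only), and the weakly basic phosphonate anion should spare the β-silyloxy ketone.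

Step 8
Reactants: 12 dienoate
Product: 13 ethyl (2E,4S,5S)-4-{3-[(4-methoxybenzyl)oxy]propyl}-3-methyl-8-oxo-5-(triethylsilyloxy)non-2-enoate
Conditions: PdCl2 (10 mol%), Cu(OAc)2, O2 (1 atm), DMA/H2O, rt
Reagents that add atoms: water, O
Why: Tsuji–Wacker oxidation: Markovnikov hydroxypalladation and β-hydride elimination convert only the monosubstituted alkene into the methyl ketone (the trisubstituted enoate is inert), and Cu(OAc)2 keeps the medium buffered for the TES ether.

Step 9
Reactants: 13 keto enoate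
Product: 14 ethyl 2-[(1S,2S,3S,6S)-6-hydroxy-2-{3-[(4-methoxybenzyl)oxy]propyl}-1,6-dimethyl-3-(triethylsilyloxy)cyclohexyl]acetate
Conditions: SmI2 (2.5 equiv), HMPA (10 equiv), t-BuOH (2 equiv), THF, −78 → 0 °C
Reagents that add atoms: none
Why: SmI2–HMPA transfers one electron to the C10 methyl ketone, the samarium ketyl adds to C11 (the β-carbon of the enoate), a second electron turns the α-ester radical into a samarium enolate, and t-BuOH protonates it at C12. The closest known reaction type is the samarium diiodide ketyl–olefin (ketone–enoate) reductive cyclisation. The cyclohexane closes in the 6-exo-trig mode through a chair in which the C6 side chain and the C7 silyloxy group, trans to each other from the syn aldol, both sit equatorial. C10 is set by the bulky HMPA-solvated O–Sm group taking the equatorial site, trans to the developing C12 arm and away from the ester; C11 is set by the acceptor double bond lying equatorial with C6–H eclipsing it (least allylic strain, the E-enoate having only H cis to C6), which leaves the C11 methyl axial and cis to the C6 chain. The step needs cyclisation to outrun simple ketone reduction and one diastereomer out of four; the electron-poor enoate and the two equatorial anchors should secure this. A C10 epimer would show itself by closing to a γ-lactone.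

Step 10
Reactants: 14 cyclohexanol ester
Product: 15 ethyl 2-[(1S,2S,3S,6S)-2-{3-[(4-methoxybenzyl)oxy]propyl}-1,6-dimethyl-3,6-bis(triethylsilyloxy)cyclohexyl]acetate
Conditions: TESOTf, 2,6-lutidine, CH2Cl2, 0 °C → rt
Reagents that add atoms: triethylsilyl triflate, CC[Si](CC)(CC)OS(=O)(=O)C(F)(F)F
Why: Silylation of the hindered tertiary alcohol with the silyl triflate; protection is needed because a free C10 hydroxyl would close a tetrahydrofuran onto C13 once that carbon is activated.

Step 11
Reactants: 15 bis-silyl ester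
Product: 16 2-[(1S,2S,3S,6S)-2-{3-[(4-methoxybenzyl)oxy]propyl}-1,6-dimethyl-3,6-bis(triethylsilyloxy)cyclohexyl]ethanol
Conditions: LiAlH4, Et2O, 0 °C
Reagents that add atoms: none
Why: Hydride reduction of the ester to the primary C13 alcohol; silyl and PMB ethers are inert.

Step 12
Reactants: 16 primary alcohol
Product: 17 C13 iodide (16 with 2-iodoethyl in place of 2-hydroxyethyl)
Conditions: I2, PPh3, imidazole, CH2Cl2, 0 °C → rt
Reagents that add atoms: iodine, II
Why: Appel-type iodination: SN2 displacement of the alkoxyphosphonium ion by iodide at the primary carbon.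

Step 13
Reactants: 18 geranial
Product: 19 (4R,5E)-6,10-dimethylundeca-5,9-dien-1-yn-4-ol
Conditions: allenyl-B(pin), (R)-3,3′-bis(2,4,6-triisopropylphenyl)-1,1′-binaphthyl-2,2′-diyl hydrogen phosphate (10 mol%), 4 Å MS, toluene, −20 °C
Reagents that add atoms: allenylboronic acid pinacol ester, C=C=CB1OC(C)(C)C(C)(C)O1
Why: Brønsted acid-catalysed allenylboration (SE2′ propargylation through a six-membered chair in which the phosphoric acid binds the boronate oxygen and the formyl hydrogen); the (R)-acid should expose the Re face of the aldehyde and so set C17 as R.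

Step 14
Reactants: 19 homopropargylic alcohol
Product: 21 (1E,4R,5E)-1-iodo-2,6,10-trimethylundeca-1,5,9-trien-4-ol, via bis(dimethylaluminium) vinylalane alkoxide 20 (not isolated)
Conditions: AlMe3 (3 equiv), Cp2ZrCl2 (0.3 equiv), CH2Cl2, 0 °C → rt; then I2, THF, −30 → 0 °C
Reagents that add atoms: trimethylaluminium, C[Al](C)C; iodine, II
Why: Negishi zirconium-catalysed carboalumination: methyl and aluminium add syn with methyl on the internal carbon, the hydroxyl is carried as its aluminium alkoxide, and iodinolysis with retention should give the 1E vinyl iodide (kept at or below rt to avoid isomerisation of the alkenylalane).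

Step 15
Reactants: 21 iodo alcohol
Product: 22 (1E,4R,5E)-4-(tert-butyldimethylsilyloxy)-1-iodo-2,6,10-trimethylundeca-1,5,9-triene
Conditions: TBSCl, imidazole, DMF, rt
Reagents that add atoms: tert-butyldimethylsilyl chloride, CC(C)(C)[Si](C)(C)Cl
Why: Standard silylation; TBS at C17 survives the later removal of the secondary TES ether and shields the allylic alcohol from MnO2.

Step 16
Reactants: 17 C13 iodide; 22 vinyl iodide
Product: 25 coupled polyene (C3–OPMB; C7–OTES; C10–OTES; C17–OTBS; 14E; 18E), via alkyllithium 23 (not isolated), via alkylzinc chloride 24 (not isolated)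
Conditions: 17, t-BuLi (2.1 equiv), Et2O, −78 °C; ZnCl2, THF, −78 °C → rt; then 22, Pd(PPh3)4 (5 mol%), rt
Reagents that add atoms: none
Why: Negishi sp3–sp2 cross-coupling: iodine–lithium exchange, transmetalation to zinc and coupling catalysed by zerovalent palladium proceed with retention of the vinyl iodide geometry, so the 14E double bond is the one set in step 14.

Step 17
Reactants: 25 coupled polyene
Product: 26 C3 alcohol
Conditions: DDQ, CH2Cl2/pH 7 buffer, 0 °C
Reagents that add atoms: none
Why: Oxidative PMB cleavage (hydride abstraction by DDQ at the electron-rich benzylic position, then hydrolysis of the oxocarbenium ion); silyl ethers and the isolated trisubstituted alkenes should not react in buffered medium.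

Step 18
Reactants: 26 C3 alcohol
Product: 27 C3 2-bromopropanoate (both epimers at the bromine-bearing carbon)
Conditions: 2-bromopropanoyl bromide, pyridine, CH2Cl2, 0 °C
Reagents that add atoms: 2-bromopropanoyl bromide, CC(Br)C(Br)=O
Why: O-Acylation of the only free (primary) hydroxyl with an acid bromide; the configuration of the bromide-bearing carbon is irrelevant because it becomes sp2.

Step 19
Reactants: 27 bromo ester
Product: 28 C7 alcohol
Conditions: PPTS, MeOH/CH2Cl2, 0 °C
Reagents that add atoms: none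
Why: Acid-catalysed methanolysis of silyl ethers is governed by sterics, so the secondary TES ether at C7 should be cleaved well before the hindered tertiary TES ether and the TBS ether.

Step 20
Reactants: 28 C7 alcohol
Product: 29 C7 ketone
Conditions: Dess–Martin periodinane, NaHCO3, CH2Cl2, rt
Reagents that add atoms: none
Why: Dess–Martin oxidation under buffered, non-basic conditions gives the C7 ketone without epimerising the adjacent C6.

Step 21
Reactants: 29 keto bromo ester
Product: 30 eight-membered β-hydroxy lactone (C2–C7 bond; mixture at C2 and C7)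
Conditions: SmI2 (2.5 equiv), THF, −78 °C, slow addition at high dilution
Reagents that add atoms: none
Why: Intramolecular samarium Reformatsky reaction: two-electron reduction of the C–Br bond gives a samarium enolate that adds to the C7 ketone within a chelate, a template effect that makes medium-ring lactones accessible; the two new centres are destroyed in step 22.

Step 22
Reactants: 30 β-hydroxy lactone
Product: 32 α,β-unsaturated eight-membered lactone (C2=C7; C1 cis to C6), via tertiary acetate 31 (not isolated)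
Conditions: Ac2O, DMAP, Et3N, CH2Cl2, rt; then DBU, toluene, 60 °C
Reagents that add atoms: none
Why: Acetylation followed by E1cB elimination: only C2–H is activated towards loss of the C7 acetate, so the double bond can form only between C2 and C7, and within the eight-membered ring it can only be cis, which places C1 on the side of C6 (2Z) whatever the configuration of 30.

Step 23
Reactants: 32 unsaturated lactone
Product: 33 C1,C3-diol
Conditions: i-Bu2AlH, CH2Cl2, −78 → 0 °C
Reagents that add atoms: none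
Why: 1,2-Reduction of the unsaturated lactone by the aluminium hydride gives the allylic C1 alcohol and frees the C3 alcohol with the alkene geometry untouched.

Step 24
Reactants: 33 diol
Product: 34 enal (C10–OTES, C17–OTBS)
Conditions: MnO2, CH2Cl2, rt
Reagents that add atoms: none
Why: MnO2 oxidises allylic alcohols selectively, so the C1 alcohol becomes the enal while the saturated C3 alcohol and the silylated C17 carbinol remain.

Step 25
Reactants: 34 silylated enal
Product: 35 target compound CNP0197298.1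
Conditions: HF·pyridine, pyridine, THF, 0 °C → rt
Reagents that add atoms: none
Why: Fluoride-mediated desilylation buffered with pyridine should remove the TBS and tertiary TES ethers without isomerising the enal or ionising the allylic C17 alcohol.

**Compound list**

1 | δ-valerolactone | O=C1CCCCO1 | starting material
2 | 5-[(4-methoxybenzyl)oxy]pentanoic acid | COc1ccc(COCCCCC(O)=O)cc1 | intermediate
3 | (R)-4-benzyl-2-oxazolidinone | O=C1N[C@H](Cc2ccccc2)CO1 | starting material
4 | 5-[(4-methoxybenzyl)oxy]pentanoic pivalic anhydride | COc1ccc(COCCCCC(=O)OC(=O)C(C)(C)C)cc1 | intermediate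
5 | (R)-4-benzyl-3-{5-[(4-methoxybenzyl)oxy]pentanoyl}oxazolidin-2-one | COc1ccc(COCCCCC(=O)N2[C@H](Cc3ccccc3)COC2=O)cc1 | intermediate
6 | pent-4-enal | C=CCCC=O | starting material
7 | Z-dibutylboron enolate of 5 | COc1ccc(COCCC/C=C(\OB(CCCC)CCCC)N2[C@H](Cc3ccccc3)COC2=O)cc1 | intermediate
8 | (R)-4-benzyl-3-[(2R,3S)-3-hydroxy-2-{3-[(4-methoxybenzyl)oxy]propyl}hept-6-enoyl]oxazolidin-2-one | O=C(N1[C@H](Cc2ccccc2)COC1=O)[C@H](CCCOCc1ccc(OC)cc1)[C@@H](O)CCC=C | intermediate
9 | (2R,3S)-3-hydroxy-N-methoxy-2-{3-[(4-methoxybenzyl)oxy]propyl}-N-methylhept-6-enamide | CON(C)C(=O)[C@H](CCCOCc1ccc(OC)cc1)[C@@H](O)CCC=C | intermediate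
10 | (2R,3S)-N-methoxy-2-{3-[(4-methoxybenzyl)oxy]propyl}-N-methyl-3-(triethylsilyloxy)hept-6-enamide | CON(C)C(=O)[C@H](CCCOCc1ccc(OC)cc1)[C@@H](O[Si](CC)(CC)CC)CCC=C | intermediate
11 | (3R,4S)-3-{3-[(4-methoxybenzyl)oxy]propyl}-4-(triethylsilyloxy)oct-7-en-2-one | CC(=O)[C@H](CCCOCc1ccc(OC)cc1)[C@@H](O[Si](CC)(CC)CC)CCC=C | intermediate
12 | ethyl (2E,4S,5S)-4-{3-[(4-methoxybenzyl)oxy]propyl}-3-methyl-5-(triethylsilyloxy)nona-2,8-dienoate | CCOC(=O)/C=C(C)/[C@H](CCCOCc1ccc(OC)cc1)[C@@H](O[Si](CC)(CC)CC)CCC=C | intermediate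
13 | ethyl (2E,4S,5S)-4-{3-[(4-methoxybenzyl)oxy]propyl}-3-methyl-8-oxo-5-(triethylsilyloxy)non-2-enoate (key-step precursor) | CCOC(=O)/C=C(C)/[C@H](CCCOCc1ccc(OC)cc1)[C@@H](O[Si](CC)(CC)CC)CCC(C)=O | intermediate
14 | ethyl 2-[(1S,2S,3S,6S)-6-hydroxy-2-{3-[(4-methoxybenzyl)oxy]propyl}-1,6-dimethyl-3-(triethylsilyloxy)cyclohexyl]acetate (key-step product) | CCOC(=O)C[C@@]1(C)[C@H](CCCOCc2ccc(OC)cc2)[C@@H](O[Si](CC)(CC)CC)CC[C@]1(C)O | intermediate
15 | ethyl 2-[(1S,2S,3S,6S)-2-{3-[(4-methoxybenzyl)oxy]propyl}-1,6-dimethyl-3,6-bis(triethylsilyloxy)cyclohexyl]acetate | CCOC(=O)C[C@@]1(C)[C@H](CCCOCc2ccc(OC)cc2)[C@@H](O[Si](CC)(CC)CC)CC[C@]1(C)O[Si](CC)(CC)CC | intermediate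
16 | 2-[(1S,2S,3S,6S)-2-{3-[(4-methoxybenzyl)oxy]propyl}-1,6-dimethyl-3,6-bis(triethylsilyloxy)cyclohexyl]ethanol | OCC[C@@]1(C)[C@H](CCCOCc2ccc(OC)cc2)[C@@H](O[Si](CC)(CC)CC)CC[C@]1(C)O[Si](CC)(CC)CC | intermediate
17 | C13 iodide: 16 with 2-iodoethyl in place of 2-hydroxyethyl | ICC[C@@]1(C)[C@H](CCCOCc2ccc(OC)cc2)[C@@H](O[Si](CC)(CC)CC)CC[C@]1(C)O[Si](CC)(CC)CC | intermediate
18 | geranial | CC(C)=CCC/C(C)=C/C=O | starting material
19 | (4R,5E)-6,10-dimethylundeca-5,9-dien-1-yn-4-ol | CC(C)=CCC/C(C)=C/[C@H](O)CC#C | intermediate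
20 | bis(dimethylaluminium) vinylalane alkoxide from 19 | CC(C)=CCC/C(C)=C/[C@H](O[Al](C)C)C/C(C)=C/[Al](C)C | intermediate
21 | (1E,4R,5E)-1-iodo-2,6,10-trimethylundeca-1,5,9-trien-4-ol | CC(C)=CCC/C(C)=C/[C@H](O)C/C(C)=C/I | intermediate
22 | (1E,4R,5E)-4-(tert-butyldimethylsilyloxy)-1-iodo-2,6,10-trimethylundeca-1,5,9-triene | CC(C)=CCC/C(C)=C/[C@H](O[Si](C)(C)C(C)(C)C)C/C(C)=C/I | intermediate
23 | alkyllithium from 17 (Li in place of I) | [Li]CC[C@@]1(C)[C@H](CCCOCc2ccc(OC)cc2)[C@@H](O[Si](CC)(CC)CC)CC[C@]1(C)O[Si](CC)(CC)CC | intermediate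
24 | alkylzinc chloride from 23 | Cl[Zn]CC[C@@]1(C)[C@H](CCCOCc2ccc(OC)cc2)[C@@H](O[Si](CC)(CC)CC)CC[C@]1(C)O[Si](CC)(CC)CC | intermediate
25 | coupled polyene: core of 17 bearing on C11 the (3E,6R,7E)-6-(tert-butyldimethylsilyloxy)-4,8,12-trimethyltrideca-3,7,11-trienyl chain; C3–OPMB, C7–OTES, C10–OTES | CC(C)=CCC/C(C)=C/[C@H](O[Si](C)(C)C(C)(C)C)C/C(C)=C/CC[C@@]1(C)[C@H](CCCOCc2ccc(OC)cc2)[C@@H](O[Si](CC)(CC)CC)CC[C@]1(C)O[Si](CC)(CC)CC | intermediate
26 | C3 alcohol (25 without PMB) | CC(C)=CCC/C(C)=C/[C@H](O[Si](C)(C)C(C)(C)C)C/C(C)=C/CC[C@@]1(C)[C@H](CCCO)[C@@H](O[Si](CC)(CC)CC)CC[C@]1(C)O[Si](CC)(CC)CC | intermediate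
27 | C3 2-bromopropanoate of 26 | CC(C)=CCC/C(C)=C/[C@H](O[Si](C)(C)C(C)(C)C)C/C(C)=C/CC[C@@]1(C)[C@H](CCCOC(=O)C(C)Br)[C@@H](O[Si](CC)(CC)CC)CC[C@]1(C)O[Si](CC)(CC)CC | intermediate
28 | C7 alcohol (27 without the secondary TES group) | CC(C)=CCC/C(C)=C/[C@H](O[Si](C)(C)C(C)(C)C)C/C(C)=C/CC[C@@]1(C)[C@H](CCCOC(=O)C(C)Br)[C@@H](O)CC[C@]1(C)O[Si](CC)(CC)CC | intermediate
29 | C7 ketone bearing the C3 2-bromopropanoate | CC(C)=CCC/C(C)=C/[C@H](O[Si](C)(C)C(C)(C)C)C/C(C)=C/CC[C@@]1(C)[C@H](CCCOC(=O)C(C)Br)C(=O)CC[C@]1(C)O[Si](CC)(CC)CC | intermediate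
30 | eight-membered β-hydroxy lactone (O–C1(=O)–C2(Me)–C7(OH) tether from C3 to C7; C2 and C7 unassigned) | CC(C)=CCC/C(C)=C/[C@H](O[Si](C)(C)C(C)(C)C)C/C(C)=C/CC[C@@]1(C)[C@@H]2CCCOC(=O)C(C)C2(O)CC[C@]1(C)O[Si](CC)(CC)CC | intermediate
31 | C7 tertiary acetate of 30 | CC(C)=CCC/C(C)=C/[C@H](O[Si](C)(C)C(C)(C)C)C/C(C)=C/CC[C@@]1(C)[C@@H]2CCCOC(=O)C(C)C2(OC(C)=O)CC[C@]1(C)O[Si](CC)(CC)CC | intermediate
32 | α,β-unsaturated eight-membered lactone (C2=C7, C1 cis to C6) | CC(C)=CCC/C(C)=C/[C@H](O[Si](C)(C)C(C)(C)C)C/C(C)=C/CC[C@@]1(C)[C@@H]2CCCOC(=O)/C(C)=C2/CC[C@]1(C)O[Si](CC)(CC)CC | intermediate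
33 | C1,C3-diol (2Z allylic alcohol; C10–OTES, C17–OTBS) | CC(C)=CCC/C(C)=C/[C@H](O[Si](C)(C)C(C)(C)C)C/C(C)=C/CC[C@@]1(C)[C@H](CCCO)/C(=C(/C)CO)CC[C@]1(C)O[Si](CC)(CC)CC | intermediate
34 | 2Z enal with free C3–OH (C10–OTES, C17–OTBS) | CC(C)=CCC/C(C)=C/[C@H](O[Si](C)(C)C(C)(C)C)C/C(C)=C/CC[C@@]1(C)[C@H](CCCO)/C(=C(/C)C=O)CC[C@]1(C)O[Si](CC)(CC)CC | intermediate
35 | CNP0197298.1, (2Z,6R,10S,11S,14E,17R,18E) | CC(C)=CCC/C(C)=C/[C@H](O)C/C(C)=C/CC[C@@]1(C)[C@H](CCCO)/C(=C(/C)C=O)CC[C@]1(C)O | target

**Step count and risks**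

Total step count: 25. Longest linear sequence: 22 steps (steps 1–12 and 16–25); the vinyl iodide branch is steps 13–15.

Steps most likely to fail:

Step 9 (key cyclisation). What may go wrong: the ketyl is reduced further to the secondary alcohol or pinacol-couples before it adds to the hindered β,β-disubstituted enoate, or the closure shows poor facial selectivity at C10 and C11. Fallback, from 12 back to 16: the same C10–C11 bond would be made by a two-electron intramolecular Nozaki–Hiyama allylation instead of a radical addition. Reduction of 12 with i-Bu2AlH gives the allylic alcohol F1. Wacker oxidation of its terminal alkene (PdCl2, Cu(OAc)2, O2) gives the keto alcohol F2. MsCl, LiCl and 2,4,6-collidine in DMF convert it to the allylic chloride F3. CrCl2 in THF generates an allylchromium species that adds through its γ-carbon C11 to the C10 ketone and closes the ring to the vinyl cyclohexanol F4; a chair with the metal alkoxide equatorial should favour the same trans relation, to be confirmed. Silylation with TESOTf gives the bis-silyl ether F5. Hydroboration with 9-BBN and NaOH/H2O2 oxidation turn the vinyl group into the hydroxyethyl arm of 16.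

Step 21 (eight-membered Reformatsky closure). What may go wrong: the samarium enolate is protonated, or the aldolate reverts, before the medium ring closes, so that only debromination is seen. Fallback, from 25 back to 34: the enal would be made without any ring, by oxidative allylic transposition. PPTS in MeOH frees the C7 alcohol F6. Dess–Martin oxidation gives the ketone F7. Isopropenylmagnesium bromide (CH2=C(CH3)MgBr) with CeCl3 adds to give the tertiary allylic alcohol F8. Pyridinium chlorochromate (C5H5NH[CrO3Cl]) effects the Babler–Dauben transposition to the PMB-protected enal F9. Both geometries are expected here; the 2Z isomer would be separated and the 2E isomer re-equilibrated with a trace of iodine under light. DDQ then removes the PMB group to give 34.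

Step 7 (olefination of the hindered methyl ketone). What may go wrong: enolisation of the α-branched ketone with β-elimination of the C7 silyloxy group or epimerisation at C6, and incomplete E/Z control. Fallback, from 10 back to 12: the enoate geometry would be fixed by carbometalation. i-Bu2AlH reduces the Weinreb amide 10 to the aldehyde F10. The Ohira–Bestmann reagent (dimethyl 1-diazo-2-oxopropylphosphonate, K2CO3, MeOH) gives the terminal alkyne F11. Zirconium-catalysed carboalumination (AlMe3, Cp2ZrCl2) adds methyl and aluminium syn across the alkyne, which reacts much faster than the monosubstituted alkene, and ethyl chloroformate traps the alkenylalane with retention to give the 2E enoate 12.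

**Further compounds**

F1 | step 9 | (2E,4S,5S)-4-{3-[(4-methoxybenzyl)oxy]propyl}-3-methyl-5-(triethylsilyloxy)nona-2,8-dien-1-ol | OC/C=C(C)/[C@H](CCCOCc1ccc(OC)cc1)[C@@H](O[Si](CC)(CC)CC)CCC=C
F2 | step 9 | (5S,6S,7E)-9-hydroxy-6-{3-[(4-methoxybenzyl)oxy]propyl}-7-methyl-5-(triethylsilyloxy)non-7-en-2-one | OC/C=C(C)/[C@H](CCCOCc1ccc(OC)cc1)[C@@H](O[Si](CC)(CC)CC)CCC(C)=O
F3 | step 9 | allylic chloride of F2 (Cl in place of OH) | ClC/C=C(C)/[C@H](CCCOCc1ccc(OC)cc1)[C@@H](O[Si](CC)(CC)CC)CCC(C)=O
F4 | step 9 | vinyl cyclohexanol: 14 with vinyl in place of the ethoxycarbonylmethyl group | C=C[C@@]1(C)[C@H](CCCOCc2ccc(OC)cc2)[C@@H](O[Si](CC)(CC)CC)CC[C@]1(C)O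
F5 | step 9 | C10 triethylsilyl ether of F4 | C=C[C@@]1(C)[C@H](CCCOCc2ccc(OC)cc2)[C@@H](O[Si](CC)(CC)CC)CC[C@]1(C)O[Si](CC)(CC)CC
F6 | step 21 | C7 alcohol of 25 (secondary TES removed, PMB kept) | CC(C)=CCC/C(C)=C/[C@H](O[Si](C)(C)C(C)(C)C)C/C(C)=C/CC[C@@]1(C)[C@H](CCCOCc2ccc(OC)cc2)[C@@H](O)CC[C@]1(C)O[Si](CC)(CC)CC
F7 | step 21 | C7 ketone from F6 | CC(C)=CCC/C(C)=C/[C@H](O[Si](C)(C)C(C)(C)C)C/C(C)=C/CC[C@@]1(C)[C@H](CCCOCc2ccc(OC)cc2)C(=O)CC[C@]1(C)O[Si](CC)(CC)CC
F8 | step 21 | C7 isopropenyl tertiary alcohol (C7 unassigned) | CC(C)=CCC/C(C)=C/[C@H](O[Si](C)(C)C(C)(C)C)C/C(C)=C/CC[C@@]1(C)[C@H](CCCOCc2ccc(OC)cc2)C(O)(C(C)=C)CC[C@]1(C)O[Si](CC)(CC)CC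
F9 | step 21 | 2Z enal with C3–OPMB | CC(C)=CCC/C(C)=C/[C@H](O[Si](C)(C)C(C)(C)C)C/C(C)=C/CC[C@@]1(C)[C@H](CCCOCc2ccc(OC)cc2)/C(=C(/C)C=O)CC[C@]1(C)O[Si](CC)(CC)CC
F10 | step 7 | (2R,3S)-2-{3-[(4-methoxybenzyl)oxy]propyl}-3-(triethylsilyloxy)hept-6-enal | O=C[C@H](CCCOCc1ccc(OC)cc1)[C@@H](O[Si](CC)(CC)CC)CCC=C
F11 | step 7 | terminal alkyne from F10 (ethynyl in place of formyl) | C#C[C@H](CCCOCc1ccc(OC)cc1)[C@@H](O[Si](CC)(CC)CC)CCC=C
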